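The benzene ring of the indole is cut at C5–C6 with formal return of HBr, after the two N-protecting groups and the pyrrole C5–Br have been taken off.
The feature used: indole C4(OMe)–C5 and C7–C6(Br) are two-carbon arms on adjacent carbons of a pyrrole (a 1-methoxyvinyl group on C3, a 2,2-dibromovinyl group on C2), and pyrrole C2=C3 is the central double bond of a hexatriene.
Further cuts: the enol ether C=CH2 (ester methylenation), C=CBr2 (aldehyde olefination), the pyrrole C2–CHO bond (directed magnesiation), the central pyrrole (TosMIC plus an enoate), the enoate C=C, and the oxazole C2–pyrrole C2 bond.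
Forward order of rings: the terminal pyrrole and the oxazole are bought, the central pyrrole is made by a van Leusen synthesis, and the benzene ring is closed last by electrocyclization.
Stereochemistry: the target has no stereocenter; the E geometry of enoate 9 is lost in the pyrrole synthesis, so nothing needs control.

Key step: step 10

Assumption: ethyl 2-chloro-1,3-oxazole-5-carboxylate (3) is taken as a purchasable building block; SEM = [2-(trimethylsilyl)ethoxy]methyl, Ts (tosyl) = p-toluenesulfonyl.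

Step 1
Reactants: 1 1H-pyrrole
Product: 2 1-SEM-pyrrole
Conditions: NaH, DMF, 0 °C; SEMCl, 0 °C to rt
Reagents that add atoms: 2-(trimethylsilyl)ethoxymethyl chloride (SEMCl), C[Si](C)(C)CCOCCl
Why: N-alkylation (SN2) of the pyrrolide anion by the chloromethyl ether installs a group that withstands base, organometallics and heat and directs lithiation to C2.

Step 2
Reactants: 2 1-SEM-pyrrole; 3 ethyl 2-chloro-1,3-oxazole-5-carboxylate
Product: 6 ethyl 2-(1-SEM-pyrrol-2-yl)oxazole-5-carboxylate, via 1-SEM-pyrrol-2-yllithium 4 (not isolated), via chloro(1-SEM-pyrrol-2-yl)zinc 5 (not isolated)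
Conditions: n-BuLi, THF, –10 to 0 °C; ZnCl2, 0 °C; then 3, Pd(PPh3)4 (5 mol %), THF, 55 °C
Reagents that add atoms: none
Why: SEM-directed C2 lithiation, transmetalation to zinc and Negishi coupling at the imidoyl-type C2–Cl of the oxazole should join the two heterocycles, and the organozinc leaves the ester alone.

Step 3
Reactants: 6 ethyl 2-(1-SEM-pyrrol-2-yl)oxazole-5-carboxylate
Product: 7 [2-(1-SEM-pyrrol-2-yl)oxazol-5-yl]methanol
Conditions: i-Bu2AlH (2.5 equiv), CH2Cl2, –78 to 0 °C; aq. potassium sodium tartrate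
Reagents that add atoms: none
Why: Hydride reduction of a heteroaryl ester with i-Bu2AlH stops cleanly at the primary alcohol, and the oxazole and the SEM group are inert to it at low temperature.

Step 4
Reactants: 7 [2-(1-SEM-pyrrol-2-yl)oxazol-5-yl]methanol
Product: 9 methyl (E)-3-[2-(1-SEM-pyrrol-2-yl)oxazol-5-yl]prop-2-enoate, via 2-(1-SEM-pyrrol-2-yl)oxazole-5-carbaldehyde 8 (not isolated)
Conditions: MnO2 (10 equiv), Ph3P=CHCO2Me (1.3 equiv), CH2Cl2, rt to 40 °C
Reagents that add atoms: methyl (triphenylphosphoranylidene)acetate, COC(=O)C=P(c1ccccc1)(c1ccccc1)c1ccccc1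
Why: In this tandem oxidation–Wittig olefination the activated oxazolylmethanol is oxidized by MnO2 and the aldehyde is trapped at once by the stabilized ylide, giving mainly the E enoate, whose geometry is of no consequence for step 5.

Step 5
Reactants: 9 methyl (E)-3-[2-(1-SEM-pyrrol-2-yl)oxazol-5-yl]prop-2-enoate; 10 tosylmethyl isocyanide (TosMIC)
Product: 11 methyl 4-[2-(1-SEM-pyrrol-2-yl)oxazol-5-yl]-1H-pyrrole-3-carboxylate
Conditions: KOt-Bu, THF, 0 °C to rt
Reagents that add atoms: none
Why: Van Leusen pyrrole synthesis, in which conjugate addition of the TosMIC anion, closure of the ester enolate onto the isocyanide carbon and loss of p-toluenesulfinate give the 3,4-disubstituted pyrrole with both α positions free.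

Step 6
Reactants: 11 methyl 4-[2-(1-SEM-pyrrol-2-yl)oxazol-5-yl]-1H-pyrrole-3-carboxylate
Product: 12 methyl 4-[2-(1-SEM-pyrrol-2-yl)oxazol-5-yl]-1-tosylpyrrole-3-carboxylate
Conditions: NaH, THF, 0 °C; TsCl, 0 °C to rt
Reagents that add atoms: p-toluenesulfonyl chloride, Cc1ccc(S(=O)(=O)Cl)cc1
Why: N-sulfonylation of the only N–H in the molecule gives a group that acidifies the adjacent C–H for step 7 and lowers the aromaticity of this ring for step 10.

Step 7
Reactants: 12 methyl 4-[2-(1-SEM-pyrrol-2-yl)oxazol-5-yl]-1-tosylpyrrole-3-carboxylate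
Product: 14 methyl 2-formyl-4-[2-(1-SEM-pyrrol-2-yl)oxazol-5-yl]-1-tosylpyrrole-3-carboxylate, via pyrrol-2-ylmagnesium chloride 13 (not isolated)
Conditions: TMPMgCl·LiCl (1.3 equiv), THF, –30 to 0 °C; DMF, –30 °C to rt; aq. NH4Cl
Reagents that add atoms: N,N-dimethylformamide, CN(C)C=O
Why: Directed ortho-magnesiation with the Knochel–Hauser base should take place at C2, the only C–H flanked by both the N-sulfonyl and the ester groups, and the arylmagnesium is formylated by DMF (Bouveault formylation).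

Step 8
Reactants: 14 methyl 2-formyl-4-[2-(1-SEM-pyrrol-2-yl)oxazol-5-yl]-1-tosylpyrrole-3-carboxylate
Product: 15 methyl 2-(2,2-dibromovinyl)-4-[2-(1-SEM-pyrrol-2-yl)oxazol-5-yl]-1-tosylpyrrole-3-carboxylate
Conditions: CBr4, PPh3, Zn dust, CH2Cl2, rt (ylide preformed); then 14, 0 °C to rt
Reagents that add atoms: carbon tetrabromide, BrC(Br)(Br)Br
Why: Ramirez dibromoolefination (first stage of the Corey–Fuchs sequence) with Ph3P=CBr2 converts the aldehyde into the 1,1-dibromoalkene, and generating the ylide with zinc keeps acidic phosphonium bromide away from the SEM group.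

Step 9
Reactants: 15 methyl 2-(2,2-dibromovinyl)-4-[2-(1-SEM-pyrrol-2-yl)oxazol-5-yl]-1-tosylpyrrole-3-carboxylate
Product: 16 2-(2,2-dibromovinyl)-3-(1-methoxyvinyl)-4-[2-(1-SEM-pyrrol-2-yl)oxazol-5-yl]-1-tosylpyrrole
Conditions: Cp2TiMe2 (3 equiv), toluene/THF, 65–70 °C, dark; filtration through basic Al2O3 (Et3N-treated)
Reagents that add atoms: dimethyltitanocene (Cp2TiMe2), C[Ti](C)(C1C=CC=C1)C1C=CC=C1
Why: Petasis methylenation turns the ester carbonyl into the methyl enol ether through Cp2Ti=CH2 and an oxatitanacyclobutane under neutral conditions, which should spare the vinyl dibromide, the sulfonamide and the SEM group.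

Step 10
Reactants: 16 2-(2,2-dibromovinyl)-3-(1-methoxyvinyl)-4-[2-(1-SEM-pyrrol-2-yl)oxazol-5-yl]-1-tosylpyrrole
Product: 18 6-bromo-4-methoxy-3-[2-(1-SEM-pyrrol-2-yl)oxazol-5-yl]-1-tosylindole, via 6,6-dibromo-5,6-dihydroindole 17 (not isolated)
Conditions: 2,6-lutidine (3 equiv), degassed 1,2-dichlorobenzene, 150–160 °C, dark
Reagents that add atoms: none
Why: The pyrrole C2=C3 bond and the two vinyl arms of 16 form a cis-hexatriene that should close thermally by a disrotatory six-electron electrocyclization, joining the enol ether CH2 (future C5) to the CBr2 carbon (future C6) and giving the six-membered ring of 17. The allylic geminal dibromide 17 then loses HBr across C5–C6, driven by aromatization of both rings, which leaves one bromine on C6 and the methoxy group on C4 without any oxidant. The closest known reaction type is the thermal electrocyclization of 2,3-dialkenylpyrroles and 2,3-dialkenylindoles followed by aromatization through oxidation or loss of HX. No stereocenter survives, so the sense of rotation has no consequence, and the regiochemistry cannot vary because the C4 and C6 substituents sit on separate arms. The step needs ring closure to outrun dehydrobromination and acid damage: a weak, hindered pyridine base traps HBr, sparing the enol ether and the SEM group, but unlike amidine bases it does not turn the 1,1-dibromoalkene into a bromoalkyne. The N-sulfonyl group lowers the aromatic stabilization that the closure must interrupt, and the alternative triene running through the oxazole C4=C5 bond can close only reversibly because it has no leaving group.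

Step 11
Reactants: 18 6-bromo-4-methoxy-3-[2-(1-SEM-pyrrol-2-yl)oxazol-5-yl]-1-tosylindole
Product: 19 6-bromo-3-[2-(5-bromo-1-SEM-pyrrol-2-yl)oxazol-5-yl]-4-methoxy-1-tosylindole
Conditions: NBS (1.0 equiv), THF, –78 to 0 °C, dark
Reagents that add atoms: N-bromosuccinimide, O=C1CCC(=O)N1Br
Why: Electrophilic aromatic bromination should go to the free α position (C5) of the N-alkylpyrrole, by far the most nucleophilic site, because the indole is deactivated by the N-sulfonyl group and its 6-bromo substituent and the oxazole C4–H is much less reactive.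

Step 12
Reactants: 19 6-bromo-3-[2-(5-bromo-1-SEM-pyrrol-2-yl)oxazol-5-yl]-4-methoxy-1-tosylindole
Product: 20 6-bromo-3-[2-(5-bromo-1H-pyrrol-2-yl)-1,3-oxazol-5-yl]-4-methoxy-1H-indole
Conditions: Bu4NF (8 equiv, 1 M in THF), THF, 65 °C; aqueous work-up
Reagents that add atoms: none
Why: Fluoride-induced deprotection, in which fluoride attacks silicon of the SEM group (fragmentation to ethylene and formaldehyde) and sulfur of the N-sulfonylindole, should free both nitrogens in one operation.

Compound list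
1 | 1H-pyrrole | c1cc[nH]c1 | starting material
2 | 1-{[2-(trimethylsilyl)ethoxy]methyl}-1H-pyrrole (1-SEM-pyrrole) | C[Si](C)(C)CCOCn1cccc1 | intermediate
3 | ethyl 2-chloro-1,3-oxazole-5-carboxylate | CCOC(=O)c1cnc(Cl)o1 | starting material
4 | (1-SEM-pyrrol-2-yl)lithium | [Li]c1cccn1COCC[Si](C)(C)C | intermediate
5 | chloro(1-SEM-pyrrol-2-yl)zinc | Cl[Zn]c1cccn1COCC[Si](C)(C)C | intermediate
6 | ethyl 2-(1-SEM-1H-pyrrol-2-yl)-1,3-oxazole-5-carboxylate | CCOC(=O)c1cnc(-c2cccn2COCC[Si](C)(C)C)o1 | intermediate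
7 | [2-(1-SEM-1H-pyrrol-2-yl)-1,3-oxazol-5-yl]methanol | OCc1cnc(-c2cccn2COCC[Si](C)(C)C)o1 | intermediate
8 | 2-(1-SEM-1H-pyrrol-2-yl)-1,3-oxazole-5-carbaldehyde | O=Cc1cnc(-c2cccn2COCC[Si](C)(C)C)o1 | intermediate
9 | methyl (E)-3-[2-(1-SEM-1H-pyrrol-2-yl)-1,3-oxazol-5-yl]prop-2-enoate | COC(=O)/C=C/c1cnc(-c2cccn2COCC[Si](C)(C)C)o1 | intermediate
10 | tosylmethyl isocyanide (TosMIC) | Cc1ccc(S(=O)(=O)C[N+]#[C-])cc1 | starting material
11 | methyl 4-[2-(1-SEM-1H-pyrrol-2-yl)-1,3-oxazol-5-yl]-1H-pyrrole-3-carboxylate | COC(=O)c1c[nH]cc1-c1cnc(-c2cccn2COCC[Si](C)(C)C)o1 | intermediate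
12 | methyl 4-[2-(1-SEM-1H-pyrrol-2-yl)-1,3-oxazol-5-yl]-1-tosyl-1H-pyrrole-3-carboxylate | COC(=O)c1cn(S(=O)(=O)c2ccc(C)cc2)cc1-c1cnc(-c2cccn2COCC[Si](C)(C)C)o1 | intermediate
13 | chloro{3-(methoxycarbonyl)-4-[2-(1-SEM-pyrrol-2-yl)oxazol-5-yl]-1-tosylpyrrol-2-yl}magnesium | COC(=O)c1c([Mg]Cl)n(S(=O)(=O)c2ccc(C)cc2)cc1-c1cnc(-c2cccn2COCC[Si](C)(C)C)o1 | intermediate
14 | methyl 2-formyl-4-[2-(1-SEM-1H-pyrrol-2-yl)-1,3-oxazol-5-yl]-1-tosyl-1H-pyrrole-3-carboxylate | COC(=O)c1c(C=O)n(S(=O)(=O)c2ccc(C)cc2)cc1-c1cnc(-c2cccn2COCC[Si](C)(C)C)o1 | intermediate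
15 | methyl 2-(2,2-dibromovinyl)-4-[2-(1-SEM-1H-pyrrol-2-yl)-1,3-oxazol-5-yl]-1-tosyl-1H-pyrrole-3-carboxylate | COC(=O)c1c(C=C(Br)Br)n(S(=O)(=O)c2ccc(C)cc2)cc1-c1cnc(-c2cccn2COCC[Si](C)(C)C)o1 | intermediate
16 | 2-(2,2-dibromovinyl)-3-(1-methoxyvinyl)-4-[2-(1-SEM-1H-pyrrol-2-yl)-1,3-oxazol-5-yl]-1-tosyl-1H-pyrrole | COC(=C)c1c(C=C(Br)Br)n(S(=O)(=O)c2ccc(C)cc2)cc1-c1cnc(-c2cccn2COCC[Si](C)(C)C)o1 | intermediate
17 | 6,6-dibromo-4-methoxy-3-[2-(1-SEM-1H-pyrrol-2-yl)-1,3-oxazol-5-yl]-1-tosyl-5,6-dihydro-1H-indole | COC1=C2C(-c3cnc(-c4cccn4COCC[Si](C)(C)C)o3)=CN(S(=O)(=O)c3ccc(C)cc3)C2=CC(Br)(Br)C1 | intermediate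
18 | 6-bromo-4-methoxy-3-[2-(1-SEM-1H-pyrrol-2-yl)-1,3-oxazol-5-yl]-1-tosyl-1H-indole | COc1cc(Br)cc2c1c(-c1cnc(-c3cccn3COCC[Si](C)(C)C)o1)cn2S(=O)(=O)c1ccc(C)cc1 | intermediate
19 | 6-bromo-3-[2-(5-bromo-1-SEM-1H-pyrrol-2-yl)-1,3-oxazol-5-yl]-4-methoxy-1-tosyl-1H-indole | COc1cc(Br)cc2c1c(-c1cnc(-c3ccc(Br)n3COCC[Si](C)(C)C)o1)cn2S(=O)(=O)c1ccc(C)cc1 | intermediate
20 | 6-bromo-3-[2-(5-bromo-1H-pyrrol-2-yl)-1,3-oxazol-5-yl]-4-methoxy-1H-indole | COc1cc(Br)cc2[nH]cc(-c3cnc(-c4ccc(Br)[nH]4)o3)c12 | target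

Total step count: 12 steps.
Longest linear sequence: 12 steps, from 1H-pyrrole (1) to 20; the building blocks 3 and 10 enter as bought.

Steps most likely to fail

Step 10. The ring closure may be held back by the bromine that must rotate inward at the CBr2 terminus and by the loss of pyrrole aromaticity in the transition state. At the temperature then needed, dehydrobromination of the dibromoalkene, acid-induced loss of the enol ether or cleavage of the SEM group could overtake it. The fallback sets out from 16 and returns at 18, and replaces the pericyclic closure by a polar, metal-catalysed one. DBU in MeCN at room temperature should eliminate HBr from the 1,1-dibromoalkene (the standard route to 1-bromoalkynes) and give 2-(bromoethynyl)-3-(1-methoxyvinyl)-4-[2-(1-SEM-pyrrol-2-yl)oxazol-5-yl]-1-tosylpyrrole F1. A π-acid that does not induce a 1,2-halide shift, InCl3 (10 mol %) in toluene at 80 °C, should then bring about 6-endo-dig attack of the enol ether CH2 on the bromine-bearing alkyne carbon. Proton loss and protodemetalation give 18 with bromine still on C6.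

Step 9. Methylenation of an ester flanked by two ring substituents may be slow, titanium species may attack the dibromoalkene on prolonged heating, and the enol ether may hydrolyse during isolation. The fallback sets out from 15 and returns at 16, and builds the enol ether by elimination from a ketal instead of by carbonyl methylenation. AlMe3 and MeNH(OMe)·HCl in CH2Cl2 should convert the ester into the Weinreb amide N-methoxy-N-methyl-2-(2,2-dibromovinyl)-4-[2-(1-SEM-pyrrol-2-yl)oxazol-5-yl]-1-tosylpyrrole-3-carboxamide F2. MeMgBr in THF at –20 °C then gives 3-acetyl-2-(2,2-dibromovinyl)-4-[2-(1-SEM-pyrrol-2-yl)oxazol-5-yl]-1-tosylpyrrole F3. Trimethyl orthoformate in MeOH with catalytic pyridinium p-toluenesulfonate gives the dimethyl ketal 2-(2,2-dibromovinyl)-3-(1,1-dimethoxyethyl)-4-[2-(1-SEM-pyrrol-2-yl)oxazol-5-yl]-1-tosylpyrrole F4. Me3SiOTf and i-Pr2NEt in CH2Cl2 at –20 to 0 °C (Gassman elimination of methanol from a ketal) should then deliver 16.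

Step 12. Fluoride-induced cleavage of an N-SEM pyrrole may stall at the N-hydroxymethyl stage, the liberated formaldehyde may add back to the electron-rich rings, and the free bromopyrrole may suffer on long heating with basic fluoride. The fallback sets out from 19 and returns at 20, and uses acid-induced acetal cleavage followed by base instead of fluoride. Trifluoroacetic acid in CH2Cl2 at 0 °C to rt, then aqueous work-up, should cut the N,O-acetal and leave 6-bromo-3-{2-[5-bromo-1-(hydroxymethyl)pyrrol-2-yl]oxazol-5-yl}-4-methoxy-1-tosylindole F5. Cs2CO3 in MeOH/THF at 50–60 °C should then expel formaldehyde from the hemiaminal and remove the tosyl group by methanolysis at sulfur, giving 20.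

Further compounds
F1 | step 10 | 2-(bromoethynyl)-3-(1-methoxyvinyl)-4-[2-(1-SEM-1H-pyrrol-2-yl)-1,3-oxazol-5-yl]-1-tosyl-1H-pyrrole | COC(=C)c1c(C#CBr)n(S(=O)(=O)c2ccc(C)cc2)cc1-c1cnc(-c2cccn2COCC[Si](C)(C)C)o1
F2 | step 9 | N-methoxy-N-methyl-2-(2,2-dibromovinyl)-4-[2-(1-SEM-1H-pyrrol-2-yl)-1,3-oxazol-5-yl]-1-tosyl-1H-pyrrole-3-carboxamide | CON(C)C(=O)c1c(C=C(Br)Br)n(S(=O)(=O)c2ccc(C)cc2)cc1-c1cnc(-c2cccn2COCC[Si](C)(C)C)o1
F3 | step 9 | 3-acetyl-2-(2,2-dibromovinyl)-4-[2-(1-SEM-1H-pyrrol-2-yl)-1,3-oxazol-5-yl]-1-tosyl-1H-pyrrole | CC(=O)c1c(C=C(Br)Br)n(S(=O)(=O)c2ccc(C)cc2)cc1-c1cnc(-c2cccn2COCC[Si](C)(C)C)o1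
F4 | step 9 | 2-(2,2-dibromovinyl)-3-(1,1-dimethoxyethyl)-4-[2-(1-SEM-1H-pyrrol-2-yl)-1,3-oxazol-5-yl]-1-tosyl-1H-pyrrole | COC(C)(OC)c1c(C=C(Br)Br)n(S(=O)(=O)c2ccc(C)cc2)cc1-c1cnc(-c2cccn2COCC[Si](C)(C)C)o1
F5 | step 12 | 6-bromo-3-{2-[5-bromo-1-(hydroxymethyl)-1H-pyrrol-2-yl]-1,3-oxazol-5-yl}-4-methoxy-1-tosyl-1H-indole | COc1cc(Br)cc2c1c(-c1cnc(-c3ccc(Br)n3CO)o1)cn2S(=O)(=O)c1ccc(C)cc1
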